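**Strategy.** Everything rests on cutting C1–C2 in the quinone ring B (C1, C2, C3, C4, C4a, C8a), the bond between the C1 carbonyl on C8a and the enolic C2. C2, C3, the side-chain CH2, CH(CH3) and its oxygen are a hidden (S)-γ-valerolactone. The deacetylated target is an isomer of that lactone's aldol adduct with 3,4,6-trimethoxybenzocyclobutenedione. The C6 and C8 methoxy groups deactivate C1, so the enolate attacks C4. The precursor is this adduct as a bis-silylated ketene acetal, holding a C1–C4 bond foreign to the target. Heating breaks that bond to an o-quinoid ketene whose 6π closure makes C1–C2, rearomatises ring A and sets the quinone oxidation level without oxidant. Hydroxide then cuts the lactone tether.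

Key step: step 5

Assumption: atom labels C1 to C8a are those of the naphthoquinone core of the target and are kept for the same atoms in every precursor; both regioisomers of aryne cycloadduct 5 are hydrolysed to the same dione 6, so only the isomer expected to predominate is drawn.

Step 1
Reactants: 1 methyl 2,2-dimethoxyacetate
Product: 2 tert-butyl(dimethyl)[(1,2,2-trimethoxyethenyl)oxy]silane
Conditions: LiN(iPr)2 (LDA), THF, −78 °C; TBSCl, DMPU, −78 °C to rt
Reagents that add atoms: tert-butyldimethylsilyl chloride, CC(C)(C)[Si](C)(C)Cl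
Why: Kinetic deprotonation of the acetal C–H next to the ester and O-silylation of the enolate (silyl ketene acetal formation) should give the tetraoxygenated alkene, because the enolate has no β leaving group.

Step 2
Reactants: 3 1-bromo-2,4,5-trimethoxybenzene; 2 tert-butyl(dimethyl)[(1,2,2-trimethoxyethenyl)oxy]silane
Product: 6 2,3,5-trimethoxybicyclo[4.2.0]octa-1,3,5-triene-7,8-dione (3,4,6-trimethoxybenzocyclobutenedione), via aryne 4 (not isolated), via cycloadduct 5 (not isolated)
Conditions: lithium 2,2,6,6-tetramethylpiperidide (LiTMP, 2 equiv), 2 (2 equiv), THF, −78 °C to rt; then 3 M HCl, THF, 50 °C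
Reagents that add atoms: water, O
Why: The hindered amide removes the proton flanked by Br and OMe, LiBr is lost, the electron-rich alkene adds to the aryne in a stepwise (2+2) cycloaddition (aryne–ketene silyl acetal cycloaddition), and aqueous acid then hydrolyses both acetal carbons, helped by the donor methoxy groups of ring A.

Step 3
Reactants: 7 (S)-γ-valerolactone [(5S)-5-methyloxolan-2-one]; 6 2,3,5-trimethoxybicyclo[4.2.0]octa-1,3,5-triene-7,8-dione
Product: 9 8-hydroxy-2,3,5-trimethoxy-8-[(5S)-5-methyl-2-oxooxolan-3-yl]bicyclo[4.2.0]octa-1,3,5-trien-7-one (diastereomer mixture at C3 and C4), via lithium enolate 8 (not isolated)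
Conditions: 7, LiN(iPr)2 (LDA), THF, −78 °C; cannulated into 6, THF, −78 °C; AcOH, −78 °C
Reagents that add atoms: none
Why: This is an aldol addition of a lactone enolate to a strained, non-enolisable 1,2-dione, which should occur at the C4 carbonyl (conjugated only with the C5 methoxy group) rather than at C1 (a doubly vinylogous ester through the ortho C8 and para C6 methoxy groups); the new centres C3 and C4 form as a mixture that is erased in steps 4 and 5, and the lactone C5 centre is untouched.

Step 4
Reactants: 9 8-hydroxy-2,3,5-trimethoxy-8-[(5S)-5-methyl-2-oxooxolan-3-yl]bicyclo[4.2.0]octa-1,3,5-trien-7-one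
Product: 10 8-(tert-butyldimethylsilyloxy)-8-[(5S)-2-(tert-butyldimethylsilyloxy)-5-methyl-4,5-dihydrofuran-3-yl]-2,3,5-trimethoxybicyclo[4.2.0]octa-1,3,5-trien-7-one
Conditions: TBSOTf (3 equiv), Et3N (6 equiv), CH2Cl2, 0 °C to rt; non-aqueous work-up (pentane), Et3N-deactivated silica
Reagents that add atoms: tert-butyldimethylsilyl triflate, CC(C)(C)[Si](C)(C)OS(=O)(=O)C(F)(F)F
Why: Silyl triflate and tertiary amine should silylate the tertiary carbinol and soft-enolise the lactone through its O-silylated oxocarbenium ion (silyl ketene acetal formation), while loss of the C4 oxygen is held back because a cation or exocyclic alkene at C4 would sit in the four-membered ring next to the C1 carbonyl; C3 becomes sp2 and the (S) centre is not involved.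

Step 5
Reactants: 10 8-(tert-butyldimethylsilyloxy)-8-[(5S)-2-(tert-butyldimethylsilyloxy)-5-methyl-4,5-dihydrofuran-3-yl]-2,3,5-trimethoxybicyclo[4.2.0]octa-1,3,5-trien-7-one
Product: 14 2-hydroxy-3-[(2S)-2-hydroxypropyl]-5,6,8-trimethoxynaphthalene-1,4-dione, via dienylketene 11 (not isolated), via tricyclic ketal 12 (not isolated), via dihydrofuranoquinone 13 (not isolated)
Conditions: degassed o-xylene, 140 °C; then 1 M NaOH, THF, 0 °C to rt, under N2; 1 M HCl to pH 3 at 0 °C
Reagents that add atoms: sodium hydroxide (aqueous), [Na+].[OH-]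
Why: Proposed new method: heating opens the strained C1–C4 bond of 10 in a conrotatory 4π electrocyclic reaction in which the C4 siloxy donor rotates outward, so the ketene acetal arm is turned inward toward the ketene carbon C1 of o-quinoid dienylketene 11. A disrotatory 6π electrocyclisation then closes the six-membered ring B by joining C1 to the alkene terminus C2, irreversibly because it restores the aromaticity of ring A, whereas the only fast competitor, 4π reclosure to 10, is non-destructive. The closest known reaction type is the Moore–Liebeskind rearrangement of 2-alkenyl-2-hydroxybenzocyclobutenones and 4-alkenylcyclobutenones to hydroquinones; new here is a fully substituted, doubly oxygenated terminus that cannot tautomerise and therefore stores the quinone oxidation level in ketal 12. Hydroxide removes the C4 silyl group, the naphtholate expels silanolate from C2 to give 13, and addition–elimination of hydroxide at C2 opens the dihydrofuran by cleaving the C2–O bond, so the side-chain C–O bond and the (S) centre stay intact. The ketal carbon C2 of 12 is a new stereocentre formed without control and erased at once, so no stereocontrol is needed. The step needs torquoselectivity and periselectivity (closure at C2 rather than attack of the nucleophilic C3 on the ketene), secured by the C4 siloxy group and by the fact that only closure at C2 regains the benzene ring.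

Step 6
Reactants: 14 2-hydroxy-3-[(2S)-2-hydroxypropyl]-5,6,8-trimethoxynaphthalene-1,4-dione
Product: 16 (2S)-1-(3-hydroxy-5,7,8-trimethoxy-1,4-dioxonaphthalen-2-yl)propan-2-yl acetate (target CNP0321270.1), via diacetate 15 (not isolated)
Conditions: Ac2O, pyridine, DMAP (cat.), CH2Cl2, 0 °C to rt; then MeOH, rt
Reagents that add atoms: acetic anhydride, CC(=O)OC(C)=O
Why: DMAP-catalysed acylation should acetylate both hydroxy groups, and the C2 enol acetate, a vinylogous mixed anhydride, is then cleaved selectively by methanolysis while the secondary alkyl acetate survives; recyclisation to 13 would be a disfavoured 5-endo-trig attack, and the stereocentre is not involved.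

**Compound list**
1 | methyl 2,2-dimethoxyacetate | COC(OC)C(=O)OC | starting material
2 | tert-butyl(dimethyl)[(1,2,2-trimethoxyethenyl)oxy]silane | COC(OC)=C(OC)O[Si](C)(C)C(C)(C)C | intermediate
3 | 1-bromo-2,4,5-trimethoxybenzene | COc1cc(OC)c(OC)cc1Br | starting material
4 | 3,4,6-trimethoxybenzyne | COC1=CC(OC)=C(OC)C#C1 | intermediate
5 | 8-(tert-butyldimethylsilyloxy)-2,3,5,7,7,8-hexamethoxybicyclo[4.2.0]octa-1,3,5-triene | COc1cc(OC)c2c(c1OC)C(OC)(O[Si](C)(C)C(C)(C)C)C2(OC)OC | intermediate
6 | 2,3,5-trimethoxybicyclo[4.2.0]octa-1,3,5-triene-7,8-dione | COc1cc(OC)c2c(c1OC)C(=O)C2=O | intermediate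
7 | (S)-γ-valerolactone | C[C@H]1CCC(=O)O1 | starting material
8 | lithium enolate of (S)-γ-valerolactone | C[C@H]1CC=C([O-])O1.[Li+] | intermediate
9 | 8-hydroxy-2,3,5-trimethoxy-8-[(5S)-5-methyl-2-oxooxolan-3-yl]bicyclo[4.2.0]octa-1,3,5-trien-7-one | COc1cc(OC)c2c(c1OC)C(O)(C3C[C@H](C)OC3=O)C2=O | intermediate
10 | 8-(tert-butyldimethylsilyloxy)-8-[(5S)-2-(tert-butyldimethylsilyloxy)-5-methyl-4,5-dihydrofuran-3-yl]-2,3,5-trimethoxybicyclo[4.2.0]octa-1,3,5-trien-7-one | COc1cc(OC)c2c(c1OC)C(O[Si](C)(C)C(C)(C)C)(C3=C(O[Si](C)(C)C(C)(C)C)O[C@@H](C)C3)C2=O | intermediate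
11 | o-quinoid dienylketene from ring opening of 10 | COC1=CC(OC)=C(OC)C(=C(O[Si](C)(C)C(C)(C)C)C2=C(O[Si](C)(C)C(C)(C)C)O[C@@H](C)C2)C1=C=O | intermediate
12 | (2S)-4,9a-bis(tert-butyldimethylsilyloxy)-5,6,8-trimethoxy-2-methyl-3,9a-dihydronaphtho[2,3-b]furan-9(2H)-one | COc1cc(OC)c2c(c1OC)C(O[Si](C)(C)C(C)(C)C)=C3C[C@H](C)OC3(O[Si](C)(C)C(C)(C)C)C2=O | intermediate
13 | (2S)-5,6,8-trimethoxy-2-methyl-2,3-dihydronaphtho[2,3-b]furan-4,9-dione | COc1cc(OC)c2c(c1OC)C(=O)C3=C(O[C@@H](C)C3)C2=O | intermediate
14 | 2-hydroxy-3-[(2S)-2-hydroxypropyl]-5,6,8-trimethoxynaphthalene-1,4-dione | COc1cc(OC)c2c(c1OC)C(=O)C(C[C@H](C)O)=C(O)C2=O | intermediate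
15 | 2-acetoxy-3-[(2S)-2-acetoxypropyl]-5,6,8-trimethoxynaphthalene-1,4-dione | COc1cc(OC)c2c(c1OC)C(=O)C(C[C@H](C)OC(C)=O)=C(OC(C)=O)C2=O | intermediate
16 | 2-hydroxy-3-[(2S)-2-acetoxypropyl]-5,6,8-trimethoxynaphthalene-1,4-dione (CNP0321270.1) | COc1cc(OC)c2c(c1OC)C(=O)C(C[C@H](C)OC(C)=O)=C(O)C2=O | target

**Step count.** Total steps: 6. Longest linear sequence: 6 (1, 2, 6, 9, 10, 14, 16).

**Steps most likely to fail**

Step 5 (labelled step). The closure may stall because the siloxy group on C2 has to turn inward. Prolonged heating may then erode the ketene acetal by silyl migration or protonolysis.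
- The fallback sets out from 6 and comes back at 13. It keeps the same C1–C2 closure but uses an enol ether terminus that carries hydrogen, which is established chemistry.
- (S)-Propylene oxide is opened with lithium acetylide–ethylenediamine complex in DMSO to (S)-pent-4-yn-2-ol F1.
- Br2 in CH2Cl2 at −78 °C adds anti to give (2S,4E)-4,5-dibromopent-4-en-2-ol F2.
- CuI, 1,10-phenanthroline and Cs2CO3 in hot toluene close it by intramolecular O-vinylation to (2S)-4-bromo-2-methyl-2,3-dihydrofuran F3.
- Bromine–lithium exchange with t-BuLi at −78 °C and addition to 6 should give 8-hydroxy-2,3,5-trimethoxy-8-[(5S)-5-methyl-4,5-dihydrofuran-3-yl]bicyclo[4.2.0]octa-1,3,5-trien-7-one F4.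
- Heating F4 in xylene should give (2S)-5,6,8-trimethoxy-2-methyl-2,3-dihydronaphtho[2,3-b]furan-4,9-diol F5 by ring opening, 6π closure and tautomerisation.
- Ag2O oxidises F5 to 13, which NaOH opens to 14 as in step 5.

Step 4. Deprotonation at the hindered C3–H may be incomplete, or the silyl triflate may ionise or eliminate across C3–C4.
- The fallback sets out from 9 and comes back at 10. It replaces electrophile-first enolisation by a discrete metal enolate on a carbinol that is already capped.
- TBSOTf and 2,6-lutidine at −78 °C silylate only the tertiary alcohol to 8-(tert-butyldimethylsilyloxy)-2,3,5-trimethoxy-8-[(5S)-5-methyl-2-oxooxolan-3-yl]bicyclo[4.2.0]octa-1,3,5-trien-7-one F6.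
- KN(SiMe3)2 is then added to F6 and TBSCl in THF–DMPU at −78 °C (internal quench), so the enolate is trapped before β-elimination can start.

Step 2. Three processes may lower the efficiency: competing lithiation at the proton between the two methoxy groups, addition of the amine to the aryne, and slow cycloaddition of a tetrasubstituted alkene to an aryne flanked by two methoxy groups.
- The fallback sets out from 3 and comes back at 6. It builds the second carbonyl by benzylic oxidation instead of carrying it in the alkene.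
- NaNH2 and 1,1-dimethoxyethene in refluxing THF give, through aryne 4, 2,4,5,7,7-pentamethoxybicyclo[4.2.0]octa-1,3,5-triene F7.
- Dilute HCl hydrolyses F7 to 2,4,5-trimethoxybicyclo[4.2.0]octa-1,3,5-trien-7-one F8.
- NBS (2 equiv) with dibenzoyl peroxide in refluxing PhCF3 gives 8,8-dibromo-2,4,5-trimethoxybicyclo[4.2.0]octa-1,3,5-trien-7-one F9.
- AgNO3 in aqueous acetone hydrolyses F9 to 6.

**Further compounds**
F1 | step 5 | (S)-pent-4-yn-2-ol | C#CC[C@H](C)O
F2 | step 5 | (2S,4E)-4,5-dibromopent-4-en-2-ol | Br/C=C(/Br)C[C@H](C)O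
F3 | step 5 | (2S)-4-bromo-2-methyl-2,3-dihydrofuran | C[C@H]1CC(Br)=CO1
F4 | step 5 | 8-hydroxy-2,3,5-trimethoxy-8-[(5S)-5-methyl-4,5-dihydrofuran-3-yl]bicyclo[4.2.0]octa-1,3,5-trien-7-one | COc1cc(OC)c2c(c1OC)C(O)(C3=CO[C@@H](C)C3)C2=O
F5 | step 5 | (2S)-5,6,8-trimethoxy-2-methyl-2,3-dihydronaphtho[2,3-b]furan-4,9-diol | COc1cc(OC)c2c(O)c3c(c(O)c2c1OC)C[C@H](C)O3
F6 | step 4 | 8-(tert-butyldimethylsilyloxy)-2,3,5-trimethoxy-8-[(5S)-5-methyl-2-oxooxolan-3-yl]bicyclo[4.2.0]octa-1,3,5-trien-7-one | COc1cc(OC)c2c(c1OC)C(O[Si](C)(C)C(C)(C)C)(C3C[C@H](C)OC3=O)C2=O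
F7 | step 2 | 2,4,5,7,7-pentamethoxybicyclo[4.2.0]octa-1,3,5-triene | COc1cc(OC)c2c(c1OC)C(OC)(OC)C2
F8 | step 2 | 2,4,5-trimethoxybicyclo[4.2.0]octa-1,3,5-trien-7-one | COc1cc(OC)c2c(c1OC)C(=O)C2
F9 | step 2 | 8,8-dibromo-2,4,5-trimethoxybicyclo[4.2.0]octa-1,3,5-trien-7-one | COc1cc(OC)c2c(c1OC)C(=O)C2(Br)Br
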